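The constants used here were drawn at random within sensible limits; what happens was integrated by code.

The target's drift into the isomer of the product B is slower than the consumption of the starting material, and Tuesday's and Monday's flasks differ in how long that drift runs.

| setting | Tuesday's | Monday's |
|---|---|---|
| starting material | 17 mM (fed, over 3.0 min) | 17 mM (fed, over 3.0 min) |
| reagent | 85.0 mM | 85.0 mM |
| time | 15 min | 30 min |

    starting material + reagent → isomer of the product A (k1 = 0.061 L mol⁻¹ s⁻¹)
    target ⇌ isomer of the product B (K2 = 6.8, k2 = 8.5 × 10⁻⁴ s⁻¹)
    starting material + reagent → target (k3 = 0.030 L mol⁻¹ s⁻¹)

- which of the two there is more of at the end, Tuesday's (isomer of the product A / target)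
- which of the two there is more of at the end, Monday's (isomer of the product A / target)
- final target, as a percentage of the starting material charged, in Tuesday's
- final target, as a percentage of the starting material charged, in Monday's

We begin with how the starting material divides. Two steps consume it, each with a rate equal to its constant times c(starting material) times c(reagent). In the ratio of the two rates both concentrations cancel, so the split depends on the constants. Equal constants would give an even split, the zero of our scale. Here the step to the target has 0.030 L mol⁻¹ s⁻¹ against 0.061 L mol⁻¹ s⁻¹, which pushes the split away from even. This gives the quantity we carry, the target share (a selectivity), which is the part of the consumed starting material that passes through the target: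

φ = constant to the target / sum of both constants = 33.0%

The remaining 67.0% becomes the isomer of the product A, which no step removes. Of whatever starting material has reacted, the target therefore holds at most φ, less than the isomer of the product A, in both flasks.

Next comes the timing. The reagent is in excess, and a whole charge of starting material leaves 80.0% of it, so we treat consumption as pseudo-first-order with 0.464 min⁻¹. On this estimate, material enters the target on average at the middle of the feed plus one lifetime, 3.65 min. After that, the target relaxes with the forward and back constants added, 0.0585 min⁻¹, toward 12.8% of what was made. Our reckoning:

Tuesday's: φ × (12.8% + 87.2% × exp(−0.0585 min⁻¹ × (15 min − 3.65 min))) = 19.0%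

Monday's: φ × (12.8% + 87.2% × exp(−0.0585 min⁻¹ × (30 min − 3.65 min))) = 10.4%

The forecast names isomer of the product A for Tuesday's and isomer of the product A for Monday's. It gives 19.3% (18% to 20.5%) for Tuesday's and 10.6% (9.8% to 11.4%) for Monday's, slightly above our two figures. Its grounds: “the target relaxes over about 17 minutes toward 1/7.8 of the amount formed”.

The simulation gives 19.2% target on Tuesday's and 10.6% on Monday's, with 66.7% and 67.0% of the isomer of the product A. At 15.0 min, Tuesday's flask also holds 13.5% isomer of the product B. The neighbour flask, Tuesday's with 21 mM of reagent, still has 35.8% starting material at 15.0 min, so φ of the 64.2% that reacted is 21.2%, and that flask holds 14.1% target and 7.09% isomer of the product B.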